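**Retrosynthetic overview**
1. The oxirane is made last by an enantioselective acylative ring contraction of a prochiral 3-aryl-oxetan-3-ol with (2R)-2-methylbutanoyl bromide. This one operation forms the epoxide, sets the (R) quaternary carbon and installs the side-chain ester.
2. The oxetanol precursor carries the aryl angelate (Yamaguchi, angelic acid) and the benzylic (2R)-2-methylbutanoate (Steglich), put on by two chemoselective acylations around removal of an allyl group from the phenol.
3. The aryl–C(OH) bond comes from an alkoxy-directed Br–Li exchange and addition to oxetan-3-one; the benzylic CH2OH comes from a second Br–Li exchange, DMF and NaBH4.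
4. The arene is the allyl ether of 2,5-dibromophenol, made from 1,4-dibromobenzene by ortho-lithiation, borylation and oxidation.
5. Ring order: the benzene and oxetane rings come with the building blocks; the oxirane is formed last, from the oxetane.

Assumption: (2R)-2-methylbutanoic acid and angelic acid are bought isomerically pure; the SMILES is read as (R) at the oxirane carbon, (R) in both 2-methylbutanoates and (Z) in the enoate. SQ = 3-{[3,5-bis(trifluoromethyl)phenyl]amino}-4-({3,3-dimethyl-1-oxo-1-[2-(phenanthren-9-yl)pyrrolidin-1-yl]butan-2-yl}amino)cyclobut-3-ene-1,2-dione (the unlike diastereomer), a chiral squaramide hydrogen-bond donor; whichever enantiomer of SQ delivers bromide to the pro-S CH2 of the oxetane is used.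

**Route**

Step 1
Reactants: 1 1,4-dibromobenzene
Product: 4 2,5-dibromophenol, via aryllithium 2 (not isolated), via dimethyl arylboronate 3 (not isolated)
Conditions: LiN(iPr)2 (1.1 equiv), THF, −78 °C; B(OMe)3, −78 °C to rt; AcOH, 30% H2O2, 0 °C to rt
Reagents that add atoms: hydrogen peroxide, OO
Why: The four C–H positions of 1 are equivalent and each lies ortho to bromine, so directed ortho-lithiation at −78 °C gives a single aryllithium, and borylation followed by peroxide oxidation (boronate oxidation) turns C–Li into C–OH with no stereocenter involved.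

Step 2
Reactants: 4 2,5-dibromophenol
Product: 5 1,4-dibromo-2-(prop-2-en-1-yloxy)benzene
Conditions: allyl bromide, K2CO3, acetone, reflux
Reagents that add atoms: allyl bromide, C=CCBr
Why: Williamson ether synthesis on the acidic phenol gives the allyl ether, which tolerates organolithiums at −78 °C, steers the next exchange to the neighbouring bromine and later comes off under neutral conditions.

Step 3
Reactants: 5 1,4-dibromo-2-(prop-2-en-1-yloxy)benzene; 6 oxetan-3-one
Product: 8 3-[4-bromo-2-(prop-2-en-1-yloxy)phenyl]oxetan-3-ol, via aryllithium 7 (not isolated)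
Conditions: n-BuLi (1.05 equiv), Et2O, −78 °C; then 6, −78 °C to rt; aq NH4Cl
Reagents that add atoms: none
Why: Bromine–lithium exchange is fastest at the bromine ortho to the alkoxy group (inductive and chelating assistance, the ortho effect), and the aryllithium adds to the strained ketone (1,2-addition) to give a carbinol carbon that is still prochiral because both ring CH2O arms are identical.

Step 4
Reactants: 8 3-[4-bromo-2-(prop-2-en-1-yloxy)phenyl]oxetan-3-ol
Product: 11 3-[4-(hydroxymethyl)-2-(prop-2-en-1-yloxy)phenyl]oxetan-3-ol, via dilithio species 9 (not isolated), via aldehyde 10 (not isolated)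
Conditions: n-BuLi (2.2 equiv), THF, −78 °C; DMF, −78 to 0 °C; then MeOH, NaBH4, 0 °C; aq NH4Cl
Reagents that add atoms: N,N-dimethylformamide, CN(C)C=O
Why: One equivalent of n-BuLi forms the lithium alkoxide and the second effects bromine–lithium exchange; formylation with DMF (Bouveault aldehyde synthesis) and borohydride reduction in the same pot give the benzylic alcohol while oxetane and allyl ether are inert at −78 °C.

Step 5
Reactants: 11 3-[4-(hydroxymethyl)-2-(prop-2-en-1-yloxy)phenyl]oxetan-3-ol; 12 (2R)-2-methylbutanoic acid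
Product: 13 [4-(3-hydroxyoxetan-3-yl)-3-(prop-2-en-1-yloxy)phenyl]methyl (2R)-2-methylbutanoate
Conditions: DCC, DMAP (10 mol %), CH2Cl2, 0 °C to rt
Reagents that add atoms: none
Why: Steglich esterification acylates only the primary benzylic hydroxyl, the tertiary oxetanol being too hindered, and the (R) centre of the acid is carried over unchanged because no ketene or enolate is formed.

Step 6
Reactants: 13 [4-(3-hydroxyoxetan-3-yl)-3-(prop-2-en-1-yloxy)phenyl]methyl (2R)-2-methylbutanoate
Product: 14 [3-hydroxy-4-(3-hydroxyoxetan-3-yl)phenyl]methyl (2R)-2-methylbutanoate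
Conditions: Pd(PPh3)4 (3 mol %), morpholine, THF, rt
Reagents that add atoms: none
Why: Zerovalent palladium ionises the allyl aryl ether to a π-allyl complex that morpholine traps (Tsuji–Trost deallylation), neutral conditions that leave the oxetane, the tertiary alcohol and the alkyl ester untouched.

Step 7
Reactants: 14 [3-hydroxy-4-(3-hydroxyoxetan-3-yl)phenyl]methyl (2R)-2-methylbutanoate; 15 (2Z)-2-methylbut-2-enoic acid (angelic acid)
Product: 17 2-(3-hydroxyoxetan-3-yl)-5-({[(2R)-2-methylbutanoyl]oxy}methyl)phenyl (2Z)-2-methylbut-2-enoate, via mixed anhydride 16 (not isolated)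
Conditions: 15, 2,4,6-trichlorobenzoyl chloride, Et3N, toluene, rt; then 14, rt
Reagents that add atoms: none
Why: Yamaguchi esterification through the hindered mixed anhydride transfers the angeloyl group to the phenol, which is far more reactive than the tertiary alcohol, and leaving out DMAP and heat keeps the (Z) double bond from isomerising to the tiglate.

Step 8
Reactants: 17 2-(3-hydroxyoxetan-3-yl)-5-({[(2R)-2-methylbutanoyl]oxy}methyl)phenyl (2Z)-2-methylbut-2-enoate; 12 (2R)-2-methylbutanoic acid
Product: 20 [(2R)-2-{2-[(2Z)-2-methylbut-2-enoyloxy]-4-({[(2R)-2-methylbutanoyl]oxy}methyl)phenyl}oxiran-2-yl]methyl (2R)-2-methylbutanoate, via acyl bromide 18 (not isolated), via bromohydrin ester 19 (not isolated)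
Conditions: 12, (COBr)2, CH2Cl2, 0 °C, volatiles removed; then 17, SQ (10 mol %), 4 Å MS, t-BuOMe, −60 °C; then Ag2O, CH2Cl2, −20 °C to rt, dark
Reagents that add atoms: none
Why: Proposed new method: the squaramide abstracts bromide from acyl bromide 18, so the oxetane oxygen is acylated to an O-acyloxetanium ion paired with catalyst-bound bromide; enantiodetermining SN2 delivery of that bromide to the pro-S CH2 gives (S)-bromohydrin ester 19, and Ag2O then promotes 3-exo-tet closure by the tertiary hydroxyl without forming a free alkoxide (which would let the neighbouring aryl angelate migrate), so the net change is an acylative oxetane-to-oxirane ring contraction that sets the (R) quaternary carbon and leaves it untouched in the closure; the closest known reactions are the squaramide-catalysed enantioselective addition of Me3SiBr to 3-substituted oxetanes, the Lewis-acid cleavage of oxetanes by acyl halides to 3-halopropyl esters and halohydrin-to-epoxide closure, whereas an enantioselective acyl-halide opening and the one-pot contraction of an oxetan-3-ol to a 2-(acyloxymethyl)oxirane have not been shown.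

**Compound list**
1 | 1,4-dibromobenzene | Brc1ccc(Br)cc1 | starting material
2 | (2,5-dibromophenyl)lithium | [Li]c1cc(Br)ccc1Br | intermediate
3 | dimethyl (2,5-dibromophenyl)boronate | COB(OC)c1cc(Br)ccc1Br | intermediate
4 | 2,5-dibromophenol | Oc1cc(Br)ccc1Br | intermediate
5 | 1,4-dibromo-2-(prop-2-en-1-yloxy)benzene | C=CCOc1cc(Br)ccc1Br | intermediate
6 | oxetan-3-one | O=C1COC1 | starting material
7 | [4-bromo-2-(prop-2-en-1-yloxy)phenyl]lithium | [Li]c1ccc(Br)cc1OCC=C | intermediate
8 | 3-[4-bromo-2-(prop-2-en-1-yloxy)phenyl]oxetan-3-ol | C=CCOc1cc(Br)ccc1C1(O)COC1 | intermediate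
9 | lithium 3-[4-lithio-2-(prop-2-en-1-yloxy)phenyl]oxetan-3-olate | [Li]c1ccc(C2(O[Li])COC2)c(OCC=C)c1 | intermediate
10 | 4-(3-hydroxyoxetan-3-yl)-3-(prop-2-en-1-yloxy)benzaldehyde | C=CCOc1cc(C=O)ccc1C1(O)COC1 | intermediate
11 | 3-[4-(hydroxymethyl)-2-(prop-2-en-1-yloxy)phenyl]oxetan-3-ol | C=CCOc1cc(CO)ccc1C1(O)COC1 | intermediate
12 | (2R)-2-methylbutanoic acid | CC[C@@H](C)C(=O)O | starting material
13 | [4-(3-hydroxyoxetan-3-yl)-3-(prop-2-en-1-yloxy)phenyl]methyl (2R)-2-methylbutanoate | C=CCOc1cc(COC(=O)[C@H](C)CC)ccc1C1(O)COC1 | intermediate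
14 | [3-hydroxy-4-(3-hydroxyoxetan-3-yl)phenyl]methyl (2R)-2-methylbutanoate | Oc1cc(COC(=O)[C@H](C)CC)ccc1C1(O)COC1 | intermediate
15 | (2Z)-2-methylbut-2-enoic acid (angelic acid) | C/C=C(/C)C(=O)O | starting material
16 | (2Z)-2-methylbut-2-enoic 2,4,6-trichlorobenzoic anhydride | C/C=C(/C)C(=O)OC(=O)c1c(Cl)cc(Cl)cc1Cl | intermediate
17 | 2-(3-hydroxyoxetan-3-yl)-5-({[(2R)-2-methylbutanoyl]oxy}methyl)phenyl (2Z)-2-methylbut-2-enoate | C/C=C(/C)C(=O)Oc1cc(COC(=O)[C@H](C)CC)ccc1C1(O)COC1 | intermediate
18 | (2R)-2-methylbutanoyl bromide | CC[C@@H](C)C(=O)Br | intermediate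
19 | 2-[(2S)-1-bromo-2-hydroxy-3-{[(2R)-2-methylbutanoyl]oxy}propan-2-yl]-5-({[(2R)-2-methylbutanoyl]oxy}methyl)phenyl (2Z)-2-methylbut-2-enoate | C/C=C(/C)C(=O)Oc1cc(COC(=O)[C@H](C)CC)ccc1[C@](O)(COC(=O)[C@H](C)CC)CBr | intermediate
20 | [(2R)-2-{2-[(2Z)-2-methylbut-2-enoyloxy]-4-({[(2R)-2-methylbutanoyl]oxy}methyl)phenyl}oxiran-2-yl]methyl (2R)-2-methylbutanoate (CNP0166772.1) | C/C=C(/C)C(=O)Oc1cc(COC(=O)[C@H](C)CC)ccc1[C@]1(COC(=O)[C@H](C)CC)CO1 | target

**Step count and risks**
Total steps: 8. Longest linear sequence: 8 (1 → 4 → 5 → 8 → 11 → 13 → 14 → 17 → 20).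

Three steps most likely to fail:

Step 8 (the new ring contraction). Risks are a racemic background opening by traces of HBr, acylation of the tertiary hydroxyl, low selectivity between the two CH2 arms, and partial epimerisation of acyl bromide 18. The fallback uses known chemistry, sets out from 17 and comes back at 19. The tertiary hydroxyl of 17 is silylated with N-(trimethylsilyl)imidazole in CH2Cl2 to give 5-({[(2R)-2-methylbutanoyl]oxy}methyl)-2-{3-[(trimethylsilyl)oxy]oxetan-3-yl}phenyl (2Z)-2-methylbut-2-enoate F1. The known squaramide-catalysed enantioselective addition of Me3SiBr to 3,3-disubstituted oxetanes (t-BuOMe, −78 °C) then gives 2-[(2S)-1-bromo-2,3-bis(trimethylsilyloxy)propan-2-yl]-5-({[(2R)-2-methylbutanoyl]oxy}methyl)phenyl (2Z)-2-methylbut-2-enoate F2. Citric acid in MeOH at 0 °C removes both silyl groups to give 2-[(2S)-1-bromo-2,3-dihydroxypropan-2-yl]-5-({[(2R)-2-methylbutanoyl]oxy}methyl)phenyl (2Z)-2-methylbut-2-enoate F3. Steglich esterification of its primary hydroxyl with 12 (DCC, 5 mol % DMAP, 0 °C) gives 19, which is closed with Ag2O as in step 8 to give 20.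

Step 7 (angeloylation). Risks are Z-to-E isomerisation and base-promoted migration of the new aryl ester onto the neighbouring tertiary hydroxyl through a six-membered transition state. The fallback changes the order of events so that no free hydroxyl ever sits next to the aryl ester; it sets out from 13 and comes back at 20. Allyl ether 13 is taken through the ring contraction of step 8 with 18 and SQ, the closure now being done with K2CO3 in MeCN because no aryl ester is present. This gives, through {4-[(2S)-1-bromo-2-hydroxy-3-{[(2R)-2-methylbutanoyl]oxy}propan-2-yl]-3-(prop-2-en-1-yloxy)phenyl}methyl (2R)-2-methylbutanoate F4, the epoxide [(2R)-2-{4-({[(2R)-2-methylbutanoyl]oxy}methyl)-2-(prop-2-en-1-yloxy)phenyl}oxiran-2-yl]methyl (2R)-2-methylbutanoate F5. Pd(PPh3)4 with PhSiH3 in CH2Cl2 removes the allyl group to give [(2R)-2-{2-hydroxy-4-({[(2R)-2-methylbutanoyl]oxy}methyl)phenyl}oxiran-2-yl]methyl (2R)-2-methylbutanoate F6. This phenol is likely to be labile next to the benzylic epoxide, so it is acylated at once with mixed anhydride 16 to give 20.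

Step 3 (regioselective exchange and addition). Risks are exchange at the wrong bromine and cyclisation of the ortho-lithiated allyl ether. The fallback introduces the phenol oxygen after the oxetanol instead of before; it sets out from 1 and 6 and comes back at 8. Single Br–Li exchange of 1 (n-BuLi, THF, −78 °C) and addition to 6 give 3-(4-bromophenyl)oxetan-3-ol F7. Dehydrogenative silylation with Et2SiH2 and catalytic [Ir(cod)OMe]2 gives {[3-(4-bromophenyl)oxetan-3-yl]oxy}diethylsilane F8. Iridium-catalysed hydroxyl-directed ortho C–H silylation ([Ir(cod)OMe]2, 1,10-phenanthroline, norbornene, THF, 80 °C) closes 6-bromo-1,1-diethyl-1H-spiro[2,1-benzoxasilole-3,3'-oxetane] F9. Tamao–Fleming oxidation (H2O2, KHCO3, THF/MeOH) gives 3-(4-bromo-2-hydroxyphenyl)oxetan-3-ol F10, and phenol-selective allylation (allyl bromide, K2CO3, acetone) gives 8.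

**Further compounds**
F1 | step 8 | 5-({[(2R)-2-methylbutanoyl]oxy}methyl)-2-{3-[(trimethylsilyl)oxy]oxetan-3-yl}phenyl (2Z)-2-methylbut-2-enoate | C/C=C(/C)C(=O)Oc1cc(COC(=O)[C@H](C)CC)ccc1C1(O[Si](C)(C)C)COC1
F2 | step 8 | 2-[(2S)-1-bromo-2,3-bis(trimethylsilyloxy)propan-2-yl]-5-({[(2R)-2-methylbutanoyl]oxy}methyl)phenyl (2Z)-2-methylbut-2-enoate | C/C=C(/C)C(=O)Oc1cc(COC(=O)[C@H](C)CC)ccc1[C@](O[Si](C)(C)C)(CO[Si](C)(C)C)CBr
F3 | step 8 | 2-[(2S)-1-bromo-2,3-dihydroxypropan-2-yl]-5-({[(2R)-2-methylbutanoyl]oxy}methyl)phenyl (2Z)-2-methylbut-2-enoate | C/C=C(/C)C(=O)Oc1cc(COC(=O)[C@H](C)CC)ccc1[C@](O)(CO)CBr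
F4 | step 7 | {4-[(2S)-1-bromo-2-hydroxy-3-{[(2R)-2-methylbutanoyl]oxy}propan-2-yl]-3-(prop-2-en-1-yloxy)phenyl}methyl (2R)-2-methylbutanoate | C=CCOc1cc(COC(=O)[C@H](C)CC)ccc1[C@](O)(COC(=O)[C@H](C)CC)CBr
F5 | step 7 | [(2R)-2-{4-({[(2R)-2-methylbutanoyl]oxy}methyl)-2-(prop-2-en-1-yloxy)phenyl}oxiran-2-yl]methyl (2R)-2-methylbutanoate | C=CCOc1cc(COC(=O)[C@H](C)CC)ccc1[C@]1(COC(=O)[C@H](C)CC)CO1
F6 | step 7 | [(2R)-2-{2-hydroxy-4-({[(2R)-2-methylbutanoyl]oxy}methyl)phenyl}oxiran-2-yl]methyl (2R)-2-methylbutanoate | Oc1cc(COC(=O)[C@H](C)CC)ccc1[C@]1(COC(=O)[C@H](C)CC)CO1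
F7 | step 3 | 3-(4-bromophenyl)oxetan-3-ol | OC1(c2ccc(Br)cc2)COC1
F8 | step 3 | {[3-(4-bromophenyl)oxetan-3-yl]oxy}diethylsilane | CC[SiH](CC)OC1(c2ccc(Br)cc2)COC1
F9 | step 3 | 6-bromo-1,1-diethyl-1H-spiro[2,1-benzoxasilole-3,3'-oxetane] | CC[Si]1(CC)OC2(COC2)c2ccc(Br)cc21
F10 | step 3 | 3-(4-bromo-2-hydroxyphenyl)oxetan-3-ol | Oc1cc(Br)ccc1C1(O)COC1
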